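**Plan**

Ring letters: A is the trioxygenated ring, B the para-phenylene, C the 1,2,3-trisubstituted ring with the single OH, D the ortho-disubstituted ring.
Retrosynthesis: the three phenols come from methyl ethers, and the macrocycle is cut first at the ring D–CH2CH2–ring A bridge (stilbene from an intramolecular Wittig reaction), then at the ring A–O–ring B ether (copper-catalysed arylation).
Ring C is then dismantled into 3-bromo-2-pyrone and an aryl alkynyl ether, because its OH, flanked aryloxy and ethano carbons map onto the brominated pyrone carbon and the two alkyne carbons.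
Forward: ring D phenol → dichlorovinyl ether → lithium aryloxyacetylide → alkylation with the ring B triflate → ring C by cycloaddition and CO2 loss → Br to OMe → ring A attached through oxygen → Wittig macrocyclisation → hydrogenation → demethylation.
The hindered ring C–O–ring D bond is therefore made on an unhindered phenoxide before ring C exists.
Stereochemistry: the target has no stereocentre; the only stereo-element formed (alkene geometry in step 11) is removed in step 12.

Key step: step 5

**Route**

Step 1
Reactants: 1 2-hydroxybenzaldehyde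
Product: 2 2-(1,3-dioxolan-2-yl)phenol
Conditions: ethylene glycol (3 equiv), TsOH·H2O (cat.), toluene, reflux, Dean–Stark trap
Reagents that add atoms: ethylene glycol, OCCO
Why: Acid-catalysed acetalisation with azeotropic removal of water masks the future ring D aldehyde as a dioxolane that should tolerate n-BuLi, heat, alkoxide and copper chemistry and is released by acid in step 10.

Step 2
Reactants: 2 2-(1,3-dioxolan-2-yl)phenol; 3 trichloroethylene
Product: 4 2-{2-[(E)-1,2-dichloroethenyloxy]phenyl}-1,3-dioxolane
Conditions: K2CO3 (2 equiv), DMF, 70 °C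
Reagents that add atoms: none
Why: Base turns trichloroethylene into dichloroacetylene in situ and the unhindered phenoxide adds to it in anti fashion (vinylic substitution by elimination–addition), which should give the (E)-dichlorovinyl aryl ether and sets the oxygen on what becomes the flanked ring C carbon.

Step 3
Reactants: 5 2-[4-(benzyloxy)phenyl]ethanol
Product: 6 2-[4-(benzyloxy)phenyl]ethyl trifluoromethanesulfonate
Conditions: Tf2O (1.1 equiv), 2,6-lutidine (1.2 equiv), CH2Cl2, −78 °C; cold filtration through SiO2 (pentane–CH2Cl2); used at once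
Reagents that add atoms: trifluoromethanesulfonic anhydride, O=S(=O)(OS(=O)(=O)C(F)(F)F)C(F)(F)F
Why: O-Triflation of a primary alcohol with Tf2O and a hindered pyridine base is routine, and the product is kept cold and used directly because the electron-rich aryl group can assist ionisation.

Step 4
Reactants: 4 2-{2-[(E)-1,2-dichloroethenyloxy]phenyl}-1,3-dioxolane; 6 2-[4-(benzyloxy)phenyl]ethyl trifluoromethanesulfonate
Product: 8 2-[2-({4-[4-(benzyloxy)phenyl]but-1-yn-1-yl}oxy)phenyl]-1,3-dioxolane, via lithium aryloxyacetylide 7 (not isolated)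
Conditions: 4, n-BuLi (2.1 equiv), THF, −78 → −40 °C; then 6 (1.2 equiv), THF, −78 → −20 °C; NaHCO3 (aq.) quench; chromatography on Et3N-deactivated SiO2
Reagents that add atoms: none
Why: Deprotonation and β-elimination of the dichlorovinyl ether followed by chlorine–lithium exchange is the established route to lithium alkynyl ethers, and SN2 alkylation of acetylide 7 by the primary triflate at low temperature should form the C(sp)–C(sp3) bond faster than E2 elimination to the styrene.

Step 5
Reactants: 8 2-[2-({4-[4-(benzyloxy)phenyl]but-1-yn-1-yl}oxy)phenyl]-1,3-dioxolane; 9 3-bromo-2H-pyran-2-one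
Product: 11 2-[2-(2-bromo-6-{2-[4-(benzyloxy)phenyl]ethyl}phenoxy)phenyl]-1,3-dioxolane, via bicyclic lactone 10 (not isolated)
Conditions: 9 (2.5 equiv), BHT (5 mol%), 2,6-di-tert-butyl-4-methylpyridine (10 mol%), toluene (0.5 M), sealed tube, 130 °C
Reagents that add atoms: none
Why: Proposed new method: alkynyl ether 8 should add across C3 and C6 of the ambiphilic pyrone 9 in a concerted but asynchronous [4+2] cycloaddition, the bond from the nucleophilic alkyl-bearing alkyne carbon to the electrophilic C6 leading and the bond from the oxygen-bearing alkyne carbon to the brominated C3 following, to give the bridged 2-oxabicyclo[2.2.2]octadienone 10, which expels CO2 by retro-[4+2] cycloaddition and is aromatic at once. The closest known reaction types are the Diels–Alder/decarboxylation benzannulation of 2-pyrones with alkynes and ynamines and the regioselective cycloadditions of 3-bromo-2-pyrone with enol ethers, whereas an internal aryl alkynyl ether has not been shown as the 2π partner. Ring C is closed by this intermolecular [4+2] cycloaddition, which forms both new C–C bonds (pyrone C3 to the aryloxy carbon, pyrone C6 to the alkyl carbon), followed by cycloreversion. No stereocentre results, because the two bridgehead centres of racemic 10 vanish on aromatisation. The step needs regioselectivity (bromine next to the aryloxy carbon), which the matched polarisation should secure, since the largest LUMO coefficient of 9 lies at C6 and the largest HOMO coefficient of 8 at the carbon β to oxygen. It also needs a dienophile that survives the temperature, which an aryl rather than alkyl alkynyl ether provides because it has no O-alkyl β-hydrogen for retro-ene loss of a ketene, while the hindered pyridine buffers traces of acid that would hydrate the alkyne or open the acetal.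

Step 6
Reactants: 11 2-[2-(2-bromo-6-{2-[4-(benzyloxy)phenyl]ethyl}phenoxy)phenyl]-1,3-dioxolane
Product: 12 2-[2-(2-{2-[4-(benzyloxy)phenyl]ethyl}-6-methoxyphenoxy)phenyl]-1,3-dioxolane
Conditions: NaOMe (5 equiv), CuI (0.3 equiv), DMF–MeOH (3:1), 110 °C
Reagents that add atoms: sodium methoxide, [Na+].[O-]C
Why: Copper-mediated Ullmann-type methoxylation of an aryl bromide ortho to an oxygen substituent should exchange the placeholder bromine for the ring C oxygen, with acetal and benzyl ether inert to methoxide.

Step 7
Reactants: 12 2-[2-(2-{2-[4-(benzyloxy)phenyl]ethyl}-6-methoxyphenoxy)phenyl]-1,3-dioxolane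
Product: 13 4-(2-{2-[2-(1,3-dioxolan-2-yl)phenoxy]-3-methoxyphenyl}ethyl)phenol
Conditions: H2 (1 atm), Pd/C (10%), NaHCO3 (solid, trace), EtOAc, rt; stopped when 12 is consumed
Reagents that add atoms: none
Why: Catalytic hydrogenolysis should free the ring B phenol, since a phenolic benzyl ether cleaves far faster than the 2-aryl-1,3-dioxolane in neutral ethyl acetate and no aryl halide remains in the molecule.

Step 8
Reactants: 13 4-(2-{2-[2-(1,3-dioxolan-2-yl)phenoxy]-3-methoxyphenyl}ethyl)phenol; 14 3-bromo-4,5-dimethoxybenzaldehyde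
Product: 15 3-[4-(2-{2-[2-(1,3-dioxolan-2-yl)phenoxy]-3-methoxyphenyl}ethyl)phenoxy]-4,5-dimethoxybenzaldehyde
Conditions: 14 (2 equiv), CuI (20 mol%), N,N-dimethylglycine hydrochloride (60 mol%), Cs2CO3 (3 equiv), 1,4-dioxane, 100 °C
Reagents that add atoms: none
Why: Ligand-accelerated Ullmann diaryl ether synthesis should join the unhindered ring B phenol to the ring A bromide, the excess of inexpensive 14 compensating for the slower reaction of an ortho-methoxy aryl bromide.

Step 9
Reactants: 15 3-[4-(2-{2-[2-(1,3-dioxolan-2-yl)phenoxy]-3-methoxyphenyl}ethyl)phenoxy]-4,5-dimethoxybenzaldehyde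
Product: 16 {3-[4-(2-{2-[2-(1,3-dioxolan-2-yl)phenoxy]-3-methoxyphenyl}ethyl)phenoxy]-4,5-dimethoxyphenyl}methanol
Conditions: NaBH4, MeOH–THF, 0 °C
Reagents that add atoms: none
Why: Borohydride reduction converts the only free aldehyde into the benzylic alcohol while the ring D aldehyde stays masked as its acetal.

Step 10
Reactants: 16 {3-[4-(2-{2-[2-(1,3-dioxolan-2-yl)phenoxy]-3-methoxyphenyl}ethyl)phenoxy]-4,5-dimethoxyphenyl}methanol
Product: 18 (3-{4-[2-(2-(2-formylphenoxy)-3-methoxyphenyl)ethyl]phenoxy}-4,5-dimethoxybenzyl)triphenylphosphonium bromide, via acetal phosphonium bromide 17 (not isolated)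
Conditions: PPh3·HBr (1.2 equiv), MeCN, reflux
Reagents that add atoms: triphenylphosphine hydrobromide, [Br-].c1ccc(cc1)[PH+](c1ccccc1)c1ccccc1
Why: The electron-rich benzylic alcohol should undergo acid-promoted substitution by PPh3 to the benzylphosphonium bromide, and the water released in that event hydrolyses the dioxolane in the acidic medium, so ylide precursor and aldehyde are unveiled in one operation.

Step 11
Reactants: 18 (3-{4-[2-(2-(2-formylphenoxy)-3-methoxyphenyl)ethyl]phenoxy}-4,5-dimethoxybenzyl)triphenylphosphonium bromide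
Product: 20 macrocyclic stilbene (tri-O-methyl ether of the target with CH=CH between ring D and ring A; expected as a mixture of alkene isomers), via phosphonium ylide 19 (not isolated)
Conditions: syringe-pump addition of 18 in CH2Cl2 to NaOMe (5 equiv, in MeOH) in CH2Cl2, rt, final concentration about 1 mM
Reagents that add atoms: none
Why: Intramolecular Wittig olefination of the semi-stabilised benzylic ylide with the ring D aldehyde under high dilution is the established ring closure for macrocyclic bis(bibenzyl) ethers, and the alkene geometry is immaterial because the double bond is reduced next.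

Step 12
Reactants: 20 macrocyclic stilbene
Product: 21 tri-O-methyl ether of the target (saturated macrocycle)
Conditions: H2 (1 atm), Pd/C (10%), EtOAc, rt
Reagents that add atoms: none
Why: Catalytic hydrogenation of the stilbene double bond should give the ethano bridge from either alkene isomer without touching diaryl or methyl aryl ethers.

Step 13
Reactants: 21 tri-O-methyl ether of the target
Product: 22 target macrocycle CNP0290892.0 (ring A 3,4-diol, ring C phenol)
Conditions: BBr3 (9 equiv), CH2Cl2, −78 °C → rt; then H2O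
Reagents that add atoms: none
Why: BBr3 cleavage of the three aryl methyl ethers should liberate the catechol and the ring C phenol while the two diaryl ether bonds resist.

**Compound list**

1 | 2-hydroxybenzaldehyde | O=Cc1ccccc1O | starting material
2 | 2-(1,3-dioxolan-2-yl)phenol | Oc1ccccc1C1OCCO1 | intermediate
3 | trichloroethylene | ClC=C(Cl)Cl | starting material
4 | 2-{2-[(E)-1,2-dichloroethenyloxy]phenyl}-1,3-dioxolane | Cl/C=C(/Cl)Oc1ccccc1C1OCCO1 | intermediate
5 | 2-[4-(benzyloxy)phenyl]ethanol | OCCc1ccc(OCc2ccccc2)cc1 | starting material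
6 | 2-[4-(benzyloxy)phenyl]ethyl trifluoromethanesulfonate | FC(F)(F)S(=O)(=O)OCCc1ccc(OCc2ccccc2)cc1 | intermediate
7 | lithium [2-(1,3-dioxolan-2-yl)phenoxy]ethynide | [Li]C#COc1ccccc1C1OCCO1 | intermediate (not isolated)
8 | 2-[2-({4-[4-(benzyloxy)phenyl]but-1-yn-1-yl}oxy)phenyl]-1,3-dioxolane | O(C#CCCc1ccc(OCc2ccccc2)cc1)c1ccccc1C1OCCO1 | intermediate
9 | 3-bromo-2H-pyran-2-one | O=C1OC=CC=C1Br | starting material
10 | 6-{2-[4-(benzyloxy)phenyl]ethyl}-4-bromo-5-[2-(1,3-dioxolan-2-yl)phenoxy]-2-oxabicyclo[2.2.2]octa-5,7-dien-3-one (racemic) | O=C1OC2C=CC1(Br)C(Oc3ccccc3C3OCCO3)=C2CCc4ccc(OCc5ccccc5)cc4 | intermediate (not isolated)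
11 | 2-[2-(2-bromo-6-{2-[4-(benzyloxy)phenyl]ethyl}phenoxy)phenyl]-1,3-dioxolane | Brc1cccc(CCc2ccc(OCc3ccccc3)cc2)c1Oc1ccccc1C1OCCO1 | intermediate
12 | 2-[2-(2-{2-[4-(benzyloxy)phenyl]ethyl}-6-methoxyphenoxy)phenyl]-1,3-dioxolane | COc1cccc(CCc2ccc(OCc3ccccc3)cc2)c1Oc1ccccc1C1OCCO1 | intermediate
13 | 4-(2-{2-[2-(1,3-dioxolan-2-yl)phenoxy]-3-methoxyphenyl}ethyl)phenol | COc1cccc(CCc2ccc(O)cc2)c1Oc1ccccc1C1OCCO1 | intermediate
14 | 3-bromo-4,5-dimethoxybenzaldehyde | O=Cc1cc(Br)c(OC)c(OC)c1 | starting material
15 | 3-[4-(2-{2-[2-(1,3-dioxolan-2-yl)phenoxy]-3-methoxyphenyl}ethyl)phenoxy]-4,5-dimethoxybenzaldehyde | COc1cccc(CCc2ccc(Oc3cc(C=O)cc(OC)c3OC)cc2)c1Oc1ccccc1C1OCCO1 | intermediate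
16 | {3-[4-(2-{2-[2-(1,3-dioxolan-2-yl)phenoxy]-3-methoxyphenyl}ethyl)phenoxy]-4,5-dimethoxyphenyl}methanol | COc1cccc(CCc2ccc(Oc3cc(CO)cc(OC)c3OC)cc2)c1Oc1ccccc1C1OCCO1 | intermediate
17 | (3-{4-[2-(2-[2-(1,3-dioxolan-2-yl)phenoxy]-3-methoxyphenyl)ethyl]phenoxy}-4,5-dimethoxybenzyl)triphenylphosphonium bromide | COc1cccc(CCc2ccc(Oc3cc(C[P+](c4ccccc4)(c4ccccc4)c4ccccc4)cc(OC)c3OC)cc2)c1Oc1ccccc1C1OCCO1.[Br-] | intermediate (not isolated)
18 | (3-{4-[2-(2-(2-formylphenoxy)-3-methoxyphenyl)ethyl]phenoxy}-4,5-dimethoxybenzyl)triphenylphosphonium bromide | COc1cccc(CCc2ccc(Oc3cc(C[P+](c4ccccc4)(c4ccccc4)c4ccccc4)cc(OC)c3OC)cc2)c1Oc1ccccc1C=O.[Br-] | intermediate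
19 | ylide of 18: 2-[2-(2-{4-[2,3-dimethoxy-5-(triphenylphosphoranylidenemethyl)phenoxy]phenyl}ethyl)-6-methoxyphenoxy]benzaldehyde | COc1cccc(CCc2ccc(Oc3cc(C=P(c4ccccc4)(c4ccccc4)c4ccccc4)cc(OC)c3OC)cc2)c1Oc1ccccc1C=O | intermediate (not isolated)
20 | macrocyclic stilbene, tri-O-methyl ether with CH=CH between ring D and ring A (mixture of alkene isomers, geometry left undefined) | COc1cc2cc(c1OC)Oc1ccc(cc1)CCc1cccc(OC)c1Oc1ccccc1C=C2 | intermediate
21 | tri-O-methyl ether of the target (ethano bridge in place) | COc1cc2cc(c1OC)Oc1ccc(cc1)CCc1cccc(OC)c1Oc1ccccc1CC2 | intermediate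
22 | CNP0290892.0, macrocyclic bis(bibenzyl) with ring A 3,4-diol and ring C phenol (achiral) | Oc1cc2cc(c1O)Oc1ccc(cc1)CCc1cccc(O)c1Oc1ccccc1CC2 | target

**Count and risks**

Total steps: 13. Longest linear sequence: 12 steps (steps 1, 2 and 4–13 from 2-hydroxybenzaldehyde); step 3 is a one-step branch.

Steps most likely to fail:

1. Step 5 (the step proposed as new). The cycloaddition may be too slow at temperatures the alkynyl ether tolerates, so that oligomerisation of 8 or pyrone decomposition wins, or the orientation of addition may not be clean. Fallback by known chemistry, setting out from 2 and returning at 11: SNAr of the phenoxide of 2 on 3-bromo-2-fluorobenzaldehyde (K2CO3, DMF, 100 °C) should give 3-bromo-2-[2-(1,3-dioxolan-2-yl)phenoxy]benzaldehyde F1. Wittig reaction of F1 with [4-(benzyloxy)benzyl]triphenylphosphonium chloride (KOtBu, THF) should give the stilbene 2-[2-(2-bromo-6-{2-[4-(benzyloxy)phenyl]ethenyl}phenoxy)phenyl]-1,3-dioxolane F2 as an alkene mixture. Diimide reduction of F2 (TsNHNH2, NaOAc, DME–H2O, reflux) spares the aryl bromide and the benzyl ether and delivers 11.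

2. Step 4. The triflate may be lost by E2 elimination or by aryl-assisted ionisation before it is alkylated, and the lithiated vinyl ether may expel aryloxide instead of chloride. Fallback setting out from 2 and returning at 8: commercial 3-[4-(benzyloxy)phenyl]propan-1-ol is oxidised with Dess–Martin periodinane to 3-[4-(benzyloxy)phenyl]propanal F3. Dibromo-olefination of F3 (CBr4, PPh3, CH2Cl2, 0 °C; first stage of the Corey–Fuchs sequence) gives 1-(benzyloxy)-4-(4,4-dibromobut-3-en-1-yl)benzene F4. Copper-catalysed C–O coupling of F4 with phenol 2 (CuI, 2,2'-bipyridine, K3PO4, toluene, 110 °C) should give the bromo enol ether 2-[2-({(1Z)-1-bromo-4-[4-(benzyloxy)phenyl]but-1-en-1-yl}oxy)phenyl]-1,3-dioxolane F5. Anti dehydrobromination of F5 (KOtBu, 1,4-dioxane, rt) gives 8 without any phenethyl electrophile.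

3. Step 11. Intermolecular olefination may outrun ring closure and lead to oligomers. Fallback setting out from 15 and returning at 20: hydrolysis of the dioxolane (HCl aq., THF, rt) gives the dialdehyde 3-[4-(2-{2-(2-formylphenoxy)-3-methoxyphenyl}ethyl)phenoxy]-4,5-dimethoxybenzaldehyde F6. Intramolecular McMurry coupling of F6 with low-valent titanium generated from TiCl4 and Zn (pyridine, THF, reflux, slow addition) should give 20.

**Further compounds**

F1 | step 5 | 3-bromo-2-[2-(1,3-dioxolan-2-yl)phenoxy]benzaldehyde | O=Cc1cccc(Br)c1Oc1ccccc1C1OCCO1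
F2 | step 5 | 2-[2-(2-bromo-6-{2-[4-(benzyloxy)phenyl]ethenyl}phenoxy)phenyl]-1,3-dioxolane (alkene mixture) | Brc1cccc(C=Cc2ccc(OCc3ccccc3)cc2)c1Oc1ccccc1C1OCCO1
F3 | step 4 | 3-[4-(benzyloxy)phenyl]propanal | O=CCCc1ccc(OCc2ccccc2)cc1
F4 | step 4 | 1-(benzyloxy)-4-(4,4-dibromobut-3-en-1-yl)benzene | BrC(Br)=CCCc1ccc(OCc2ccccc2)cc1
F5 | step 4 | 2-[2-({(1Z)-1-bromo-4-[4-(benzyloxy)phenyl]but-1-en-1-yl}oxy)phenyl]-1,3-dioxolane | Br/C(Oc1ccccc1C1OCCO1)=C\CCc1ccc(OCc2ccccc2)cc1
F6 | step 11 | 3-[4-(2-{2-(2-formylphenoxy)-3-methoxyphenyl}ethyl)phenoxy]-4,5-dimethoxybenzaldehyde | COc1cccc(CCc2ccc(Oc3cc(C=O)cc(OC)c3OC)cc2)c1Oc1ccccc1C=O
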